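At early times substrate leaves by two routes: Tuesday's flask had lost 78.0 % of it by 120 min, more than the 35.9 % its partner could take. On Wednesday bis adduct still reads 0 % at 15.0 min, with 33 % of the substrate left, so it grows from a first product.

the same everywhere: substrate 0.39 M
- Tuesday's: partner 0.14 M; run made earlier
- Wednesday's: partner 2.6 M; run made earlier
- oak: partner 0.200 M; time 3.0 h
- alder: partner 0.780 M; time 3.0 h
- maple: partner 1.50 M; time 3.0 h
- birch: partner 3.00 M; time 3.0 h
- larch: partner 1.20 M; time 3.0 h

| run | time / min | bis adduct / % | substrate / % |
|---|---|---|---|
| Tuesday's | 10.0 | 0 | 79 |
| Tuesday's | 25.0 | 0 | 59 |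
| Tuesday's | 50.0 | 0 | 39 |
| Tuesday's | 120 | 0 | 22 |
| Wednesday's | 15.0 | 0 | 33 |
| Wednesday's | 40.0 | 6 | 6 |
| Wednesday's | 80.0 | 11 | 1 |
| Wednesday's | 120 | 18 | 0 |

(scatter of a reading: 1.5 percentage points)

- the earlier runs were read with a standard deviation of 1.5 percentage points

* all flasks from highest to lowest amount of bis adduct, in percent of the substrate charged, at 3.0 h (oak / alder / maple / birch / larch)
* the same order at 25 h (oak / alder / maple / birch / larch)
* the amount of bis adduct, in percent of the substrate charged of the flask you put first, at 3.0 h
* the amount of bis adduct, in percent of the substrate charged of the flask you put last, at 3.0 h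

The reckoning here treats the first stage as over and follows the second. Let s be the initial rate of self-loss over that of the partner route. A share Y = ln(1+s)/s then reaches the first product, and the free partner is P, the charge less Y times the substrate charged. With partner in excess the second step is pseudo-first-order, so bis adduct = Y(1 − e^(−x)), where x = kPt and k is the second-step constant.

The inputs are weighed in turn for birch. Rough readings give a self-loss constant of 0.0313 min⁻¹ from Tuesday and a decay constant of 0.0739 min⁻¹ from Wednesday, so s = 0.367 and Y = 85.2 %. The speed of the first stage drops out of this reckoning for birch, since its substrate half-life, scaled from Wednesday's decay constant, is 8.13 min, shorter than 3.0 h. Doubling s multiplies Y by just 0.880, so s can stay rough. The exposure x must be known well, and it rests on Wednesday's 18 %, read with a scatter of 1.5 points.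

That reading gives x = 0.243 on Wednesday, with P = 2.27 M. Scaling by Pt, with P = 2.67 M, gives birch's second-step exposure, x = kPt, as 0.428, and so 29.6 % of bis adduct. With the substrate charge and the time held, Y and x in this reckoning are higher for birch than for oak and both rise with the partner charge, so the reckoned order at both times follows that charge, birch first and oak last. Oak, with its whole charge counted as free and its first stage taken as over, reckons to 1.09 %, but its scaled substrate half-life is 122 min against 3.0 h, so that figure errs high.

The forecast, reasoning that “More partner improves both mono yield and bis formation, so the order follows partner at both times”, gives birch > maple > larch > alder > oak at 3.0 h, birch > maple > larch > alder > oak at 25 h, 29 % and 0.3 %.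

The flasks give birch > maple > larch > alder > oak at 3.0 h and birch > maple > larch > alder > oak at 25 h, with 28.2 % in birch and 0.332 % in oak.

    substrate + partner → first product + by-product (k = 0.0250 M⁻¹ min⁻¹)
    partner + first product → bis adduct + by-product (k = 9.10 × 10⁻⁴ M⁻¹ min⁻¹)
    2 substrate → homo dimer (k = 0.0310 M⁻¹ min⁻¹)

At 3.00 h birch holds 58.0 % of first product beside its bis adduct, and 13.8 % stands as homo dimer. For maple, s = 0.734 and Y = 75.0 %. Birch's exposure scaled to maple's free partner gives x = 0.194, hence 13.2 % of bis adduct by this reckoning. Maple holds 11.8 % at 3.00 h.

The numbers in the tables are simulated from invented constants.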